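The data are calculated with made-up constants; noise was put on by code.

In the amber flask, free [J] falls faster than E rises. The amber flask, with J at 0.031 M and Q at 2.00 equiv, is itself the flask I am asked about, followed so far.

- amber: J 0.031 M; Q 2 equiv; the very flask that is asked about, followed so far
- flask: J 0.031 M; Q 2.00 equiv; time 8.0 min

- amber (time / s: E / %, J / %): 10.0: 1.0, 98.1; 15.0: 1.5, 97.0; 25.0: 2.3, 93.7; 40.0: 3.7, 91.4; 60.0: 5.1, 86.5; 80.0: 6.8, 83.8

(standard deviation of a reading: 0.5 percentage points)

- a reading or a percentage of E counts all its forms, free or not
- a reading of J is of its free form alone

- amount of E in percent of the J charged, at 50 s, 3.0 min and 8.0 min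

The two numbers at first seem not to fit. At 80.0 s, [J] is down by 16 percentage points, yet E is up by 6.8%. One E for each J lost means two equal numbers, and these two differ.

Yet the two readings count different things: the J reading counts free J, and E counts all its forms. J can be held or diverted out of sight.

So I divide the rate of J loss by the rate of E gain, and time drops out. I call the result the price of E, the J missing per E made, and at 80.0 s it reads 2.38. This is the inverse of the selectivity. At 40.0 s it reads 2.32, so it looks steady within the scatter.

Next I need the J loss. The same last reading gives a first-order constant of 0.00221 /s, which I hold fixed. Dividing the J lost by the price, I reckon E at 4.39% after 50 s, 13.8% after 3.0 min and 27.4% after 8.0 min.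

The forecast, a little below mine at the two later times, gives 4.4%, 13.5% and 27%, and says “the extra J is probably held by E in a complex, or else lost to a side path”.

The flask gives 4.58%, 13.7% and 24.9%, so my last figure stands above it.

    J + Q ⇌ E (K = 3.60 /M, k = 0.0160 /M/s)
    J + Q → D (k = 0.00680 /M/s)
    J + E ⇌ L, settled at all times (K = 790 /M)

At 8.00 min the price in this flask is 2.37: of the J missing, 24.9% is E, counting the E inside L, 11.6% is D, and about 22.7% is the second J inside L. At that time in this flask the forward step to E, taken alone, uses Q 2.4 times as fast as the step to D, and net turnover stands at 24.9% to E against 11.6% to D, in percent of the J charged. By 80.0 min in this flask, E has slipped to 20.8%, D has grown to 42.3%, and the price stands at 3.86.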